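**Strategy.** The target is a methylene-bridged dimer of 7-acetyl-3,6,8-trihydroxy-4,4-dimethylnaphthalen-1(4H)-one. Each ring B is a cyclic β-diketone (C1 ketone, C3 enol) flanked by the quaternary C4, so it is disconnected at C2–C3 to an ortho-acetylaryl isobutyrate: C3 is an ester carbon without α-hydrogen, C2 the methyl of an aryl ketone. In one pot, a Dieckmann condensation forms the C2–C3 bond and closes ring B; C2, now the most acidic carbon, then condenses with formaldehyde (Knoevenagel–Michael), joining two halves through the C2–CH2–C2' bridge as the presumed biosynthesis does. The precursor is a protecting-group-free diacetylresorcinol ester made in two steps.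

Key step: step 3

Remark: the target has no stereocentre and its SMILES shows one of several equivalent enol tautomers of the two ring B β-diketone units. Locants C1–C8a follow the naphthalen-1(4H)-one numbering of one half; positions of the benzene precursors are written "phenyl C2" and so on, counted from the carbon that bears the side chain.

**Step 1**
Reactants: 1 methyl 2-(3,5-dimethoxyphenyl)acetate
Product: 2 methyl 2-(3,5-dimethoxyphenyl)-2-methylpropanoate
Conditions: NaH (2.5 equiv), MeI (3 equiv), THF/DMF, 0 °C to rt
Reagents that add atoms: iodomethane, CI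
Why: Double enolate C-alkylation, in which the benzylic ester enolate is methylated twice and the reaction should stop at the quaternary carbon because no α-hydrogen remains; no stereocentre is formed.

**Step 2**
Reactants: 2 methyl 2-(3,5-dimethoxyphenyl)-2-methylpropanoate
Product: 5 methyl 2-(2,4-diacetyl-3,5-dihydroxyphenyl)-2-methylpropanoate, via monoacetyl diether 3 (not isolated), via diacetyl diether 4 (not isolated)
Conditions: AcCl (3 equiv), AlCl3 (6 equiv), ClCH2CH2Cl, 0 °C to 60 °C; then ice, aq. HCl
Reagents that add atoms: acetyl chloride, CC(Cl)=O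
Why: Friedel–Crafts acylation followed by chelation-assisted ether cleavage: the first acetyl should enter phenyl C2 (para to one methoxy group) and, being twisted out of plane, deactivate the ring only weakly, the second can then only enter phenyl C4 between the two oxygens because phenyl C6 would place the quaternary carbon between two acetyl groups, and on warming AlCl3 should cleave both methyl ethers, each of which sits ortho to an acetyl carbonyl.

**Step 3**
Reactants: 5 methyl 2-(2,4-diacetyl-3,5-dihydroxyphenyl)-2-methylpropanoate (two molecules)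
Product: 8 2,2'-methylenebis(7-acetyl-3,6,8-trihydroxy-4,4-dimethylnaphthalen-1(4H)-one), via Dieckmann monomer 6 (not isolated), via 2-methylidene trione 7 (not isolated)
Conditions: KOtBu (5 equiv), THF/DMSO, 0 °C to rt; then AcOH (to pH 5), 37% aq. CH2O (0.5 equiv), rt
Reagents that add atoms: formaldehyde, C=O
Why: KOtBu should deprotonate both phenols and the methyl of the acetyl group ortho to the side chain (twisted out of conjugation by the neighbouring quaternary carbon, hence the more acidic acetyl), and this enolate carbon (future C2) attacks the ester carbonyl (future C3) with loss of methoxide to give the ring B β-diketonate of 6 irreversibly. The closest known reaction types are the Dieckmann (intramolecular Claisen) condensation of ortho-acylaryl acetic esters, the Baker–Venkataraman-type acylation of polyphenoxide ketone enolates, and the Knoevenagel–Michael condensation of cyclic 1,3-diones with formaldehyde. Ring B is closed in a 6-(enolexo)-exo-trig mode, helped by the gem-dimethyl (Thorpe–Ingold) effect at C4. After buffering with AcOH, C2 of 6 adds to formaldehyde and loses water to give 7, which a second molecule of 6 traps by Michael addition at its C2 to give 8. No stereocentre is formed, the target being achiral. The selectivity needed is secured because only the acetyl ortho to the side chain can reach the ester (the other is para to it), the ester has no α-hydrogen and cannot enolise, and the substoichiometric formaldehyde reacts at the strongly acidic C2 and not at the acetyl methyl groups or at aromatic C5–H, which is deactivated by two acyl groups and shielded by the peri gem-dimethyl group.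

**Compound list**
1 | methyl 2-(3,5-dimethoxyphenyl)acetate | COC(=O)Cc1cc(OC)cc(OC)c1 | starting material
2 | methyl 2-(3,5-dimethoxyphenyl)-2-methylpropanoate | COC(=O)C(C)(C)c1cc(OC)cc(OC)c1 | intermediate
3 | methyl 2-(2-acetyl-3,5-dimethoxyphenyl)-2-methylpropanoate | COC(=O)C(C)(C)c1cc(OC)cc(OC)c1C(C)=O | intermediate (not isolated)
4 | methyl 2-(2,4-diacetyl-3,5-dimethoxyphenyl)-2-methylpropanoate | COC(=O)C(C)(C)c1cc(OC)c(C(C)=O)c(OC)c1C(C)=O | intermediate (not isolated)
5 | methyl 2-(2,4-diacetyl-3,5-dihydroxyphenyl)-2-methylpropanoate | COC(=O)C(C)(C)c1cc(O)c(C(C)=O)c(O)c1C(C)=O | intermediate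
6 | 7-acetyl-3,6,8-trihydroxy-4,4-dimethylnaphthalen-1(4H)-one | CC(=O)c1c(O)cc2c(c1O)C(=O)C=C(O)C2(C)C | intermediate (not isolated)
7 | 7-acetyl-6,8-dihydroxy-4,4-dimethyl-2-methylidenenaphthalene-1,3(2H,4H)-dione | CC(=O)c1c(O)cc2c(c1O)C(=O)C(=C)C(=O)C2(C)C | intermediate (not isolated)
8 | 2,2'-methylenebis(7-acetyl-3,6,8-trihydroxy-4,4-dimethylnaphthalen-1(4H)-one) | CC(=O)c1c(O)cc2c(c1O)C(=O)C(CC1=C(O)C(C)(C)c3cc(O)c(C(C)=O)c(O)c3C1=O)=C(O)C2(C)C | target

**Total step count:** 3
**Longest linear sequence:** 3 steps

**Steps most likely to fail**

Step 2. Acylation next to the quaternary carbon may not take place, the two acetyl groups may enter in another pattern, or partial ether cleavage may give mixtures. The fallback sets out from 1 and puts the ortho substituent in place before the quaternary centre exists. NBS in MeCN should brominate 1 para to a methoxy group to give methyl 2-(2-bromo-3,5-dimethoxyphenyl)acetate F1. NaH/MeI then gives methyl 2-(2-bromo-3,5-dimethoxyphenyl)-2-methylpropanoate F2. Stille coupling of F2 with tributyl(1-ethoxyvinyl)stannane (Pd2(dba)3, P(tBu)3, CsF, dioxane, 100 °C) gives the enol ether methyl 2-[2-(1-ethoxyethenyl)-3,5-dimethoxyphenyl]-2-methylpropanoate F3. Hydrolysis of F3 (aq. HCl, THF) comes back to the route at 3, now isolated, which needs only the single acylation between the two oxygens and the ether cleavage (AcCl, AlCl3) to reach 5.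

Step 3. The poorly soluble polyphenoxide may enolise incompletely, the acetyl groups may undergo intermolecular Claisen or aldol condensation, or formaldehyde may hydroxymethylate the free phenol ring. The fallback sets out from 4, obtained by stopping step 2 at the diether stage (AcCl, AlCl3 (3 equiv), CH2Cl2, 0 °C). Dieckmann condensation of the bis(methyl ether) (KOtBu, THF) should give 7-acetyl-3-hydroxy-6,8-dimethoxy-4,4-dimethylnaphthalen-1(4H)-one F4, which is isolated. Condensation of F4 with formaldehyde (0.5 equiv, aq. EtOH, rt) gives 2,2'-methylenebis(7-acetyl-3-hydroxy-6,8-dimethoxy-4,4-dimethylnaphthalen-1(4H)-one) F5. Cleavage of the four ethers, all ortho to a carbonyl group, with BCl3 (CH2Cl2, −78 to 0 °C) comes back to the route at 8.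

Step 1. The alkylation may stall at the monomethyl ester, or the ester enolate may undergo Claisen self-condensation. The fallback sets out from 1, which is saponified (LiOH, THF/H2O) to 2-(3,5-dimethoxyphenyl)acetic acid F6. Its dianion is methylated in two cycles (LiN(iPr)2, MeI, THF, −78 to 0 °C) via racemic 2-(3,5-dimethoxyphenyl)propanoic acid F7 to 2-(3,5-dimethoxyphenyl)-2-methylpropanoic acid F8. Esterification of F8 (MeI, K2CO3, DMF) comes back to the route at 2.

**Further compounds**
F1 | step 2 | methyl 2-(2-bromo-3,5-dimethoxyphenyl)acetate | COC(=O)Cc1cc(OC)cc(OC)c1Br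
F2 | step 2 | methyl 2-(2-bromo-3,5-dimethoxyphenyl)-2-methylpropanoate | COC(=O)C(C)(C)c1cc(OC)cc(OC)c1Br
F3 | step 2 | methyl 2-[2-(1-ethoxyethenyl)-3,5-dimethoxyphenyl]-2-methylpropanoate | CCOC(=C)c1c(OC)cc(OC)cc1C(C)(C)C(=O)OC
F4 | step 3 | 7-acetyl-3-hydroxy-6,8-dimethoxy-4,4-dimethylnaphthalen-1(4H)-one | CC(=O)c1c(OC)cc2c(c1OC)C(=O)C=C(O)C2(C)C
F5 | step 3 | 2,2'-methylenebis(7-acetyl-3-hydroxy-6,8-dimethoxy-4,4-dimethylnaphthalen-1(4H)-one) | CC(=O)c1c(OC)cc2c(c1OC)C(=O)C(CC1=C(O)C(C)(C)c3cc(OC)c(C(C)=O)c(OC)c3C1=O)=C(O)C2(C)C
F6 | step 1 | 2-(3,5-dimethoxyphenyl)acetic acid | OC(=O)Cc1cc(OC)cc(OC)c1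
F7 | step 1 | racemic 2-(3,5-dimethoxyphenyl)propanoic acid | CC(C(=O)O)c1cc(OC)cc(OC)c1
F8 | step 1 | 2-(3,5-dimethoxyphenyl)-2-methylpropanoic acid | CC(C)(C(=O)O)c1cc(OC)cc(OC)c1
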